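**Plan**

1. Retrosynthesis: the hydroquinone (ring B) is carried as its dimethyl ether. Ring A (cyclohex-2-ene-1,4-dione) is cut at its CH=CH and traced, through the saturated 1,4-dione, to two acetyl groups on the two adjacent quaternary carbons, one of them masked as a silylalkyne.
2. The bridged core is then cut at the bond between the two quaternary carbons and at the bond from ring B to the benzylic, allylic CH. This leaves an open-chain tertiary propargylic, benzylic carbinol bearing a (Z,E)-dienone, assembled from an ynone, a bromosenecioate (lactone, then lactol) and an acyl ylide.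
3. Enabling feature: the five-membered ring (quaternary benzylic carbon, two ring-B carbons, allylic CH, second quaternary carbon) is an indane of the kind formed when a benzylic cation adds to a diene terminus and the resulting allyl cation alkylates the ortho carbon. The ortho-oxygen of ring B stabilises the cation, and the ring-C alkene makes the CH an allyl-cation terminus.
4. Forward order: ring C (cyclohexene) and the five-membered ring close together in step 7, which also creates both quaternary centres. Ring A is closed afterwards by joining the two acetyl methyl groups and desaturating. Ring B is unmasked last.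
5. Stereochemistry: the E-enone geometry and a chair-like closure set the acetyl/prenyl carbon relative to the aryl-bearing carbon; the bicycle ties in the benzylic CH; a chiral acid counter-anion selects the enantiomer.

Key step: step 7

Assumption: the sense of induction of the chiral acid cannot be derived from first principles; the enantiomer of the acid that delivers 17 would be found in a first screen, and the route is written for it.

Locants used for 17–19: 8,9-dihydro-5H-5,9-methanobenzo[7]annulene, with C-5 = benzylic CH bridgehead, C-9 = quaternary bridgehead, C-10 = bridge carbon. Locants used for 21–24: 4a,5,8,8a-tetrahydronaphthalene-1,4-dione, with C-4a = prenyl-bearing carbon, C-5 = benzylic CH, C-8a = aryl-bearing carbon.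

**Step 1**
Reactants: 1 2,5-dimethoxybenzoyl chloride; 2 ethynyltrimethylsilane
Product: 3 1-(2,5-dimethoxyphenyl)-3-(trimethylsilyl)prop-2-yn-1-one
Conditions: PdCl2(PPh3)2 (2 mol %), CuI (4 mol %), Et3N, THF, rt
Reagents that add atoms: none
Why: Acyl Sonogashira coupling, in which the acid chloride adds to zerovalent palladium and the copper acetylide delivers the alkyne; no stereocentre is formed.

**Step 2**
Reactants: 3 1-(2,5-dimethoxyphenyl)-3-(trimethylsilyl)prop-2-yn-1-one; 4 methyl (2E)-4-bromo-3-methylbut-2-enoate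
Product: 6 6-(2,5-dimethoxyphenyl)-4-methyl-6-[(trimethylsilyl)ethynyl]-5,6-dihydro-2H-pyran-2-one (racemic), via zinc dienolate 5 (not isolated)
Conditions: Zn dust (activated), THF, reflux; aq NH4Cl
Reagents that add atoms: none
Why: Vinylogous Reformatsky reaction, in which the zinc dienolate should add through its γ-carbon to the ketone carbonyl (zinc enolates add 1,2 to ynones and α-adducts revert at reflux) and the alkoxide lactonises, which locks the methyl-bearing double bond in the cis geometry needed later; the carbinol centre is racemic and is erased in step 7.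

**Step 3**
Reactants: 6 the lactone
Product: 7 6-(2,5-dimethoxyphenyl)-4-methyl-6-[(trimethylsilyl)ethynyl]-5,6-dihydro-2H-pyran-2-ol (lactol, mixture of epimers)
Conditions: i-Bu2AlH (1.1 equiv), CH2Cl2, −78 °C; Rochelle salt work-up
Reagents that add atoms: none
Why: Partial reduction of a lactone to the lactol by 1,2-hydride delivery, the tetrahedral aluminate being stable at low temperature so that the diol is not formed.

**Step 4**
Reactants: 8 5-bromo-2-methylpent-2-ene; 9 triphenylphosphine
Product: 10 (4-methylpent-3-en-1-yl)triphenylphosphonium bromide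
Conditions: MeCN, reflux
Reagents that add atoms: none
Why: SN2 alkylation of the phosphine by a primary bromide (phosphonium salt formation).

**Step 5**
Reactants: 10 (4-methylpent-3-en-1-yl)triphenylphosphonium bromide
Product: 12 6-methyl-3-(triphenyl-λ5-phosphanylidene)hept-5-en-2-one, via ylide 11 (not isolated)
Conditions: n-BuLi (1.0 equiv per 10), THF, −78 → 0 °C; then AcCl (0.5 equiv), −78 °C → rt
Reagents that add atoms: acetyl chloride, CC(Cl)=O
Why: C-acylation of a non-stabilised phosphorus ylide by an acid chloride followed by transylidation, in which a second equivalent of 11 deprotonates the acylphosphonium salt to the stabilised acyl ylide.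

**Step 6**
Reactants: 7 the lactol; 12 the acyl ylide
Product: 14 (3E,5Z)-8-(2,5-dimethoxyphenyl)-8-hydroxy-6-methyl-3-(3-methylbut-2-en-1-yl)-10-(trimethylsilyl)deca-3,5-dien-9-yn-2-one (racemic at C-8), via hydroxy-enal tautomer 13 (not isolated)
Conditions: PhCO2H (10 mol %), toluene, 100 °C
Reagents that add atoms: none
Why: Wittig olefination of the open-chain tautomer with a stabilised ylide, which should give the E-enone (acetyl trans to the diene chain, prenyl cis to it) while the ring-derived Z geometry of the methyl-bearing double bond is kept.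

**Step 7**
Reactants: 14 the tertiary carbinol
Product: 17 1-[(5R,9R,10S)-1,4-dimethoxy-7-methyl-10-(3-methylbut-2-en-1-yl)-9-[(trimethylsilyl)ethynyl]-8,9-dihydro-5H-5,9-methanobenzo[7]annulen-10-yl]ethan-1-one (acetyl on the arene side of C-10, prenyl over the C-6/C-7 alkene), via propargylic cation 15 (not isolated), via allyl cation 16 (not isolated)
Conditions: 3,3'-bis(2,4,6-triisopropylphenyl)-1,1'-binaphthalene-2,2'-diyl N-triflylphosphoramide (10 mol %, enantiomer giving (5R,9R,10S)-17), 5 Å molecular sieves, toluene, −40 → 0 °C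
Reagents that add atoms: none
Why: Proposed new method: the acid protonates the tertiary alcohol, water leaves, and the propargylic, ortho-methoxybenzylic cation 15 stays paired with the chiral phosphoramide anion; its carbon attacks the acetyl-bearing end of the (Z,E)-diene in a 6-endo-trig closure of ring C (attack at the neighbouring β-carbon would place the charge next to the ketone), and the allyl cation 16 is then taken by the free ortho carbon of ring B in a 5-exo-trig Friedel–Crafts closure of the five-membered ring. The closest known reaction types are the formal (3+2) cycloaddition of benzylic cations with alkenes and 1,3-dienes to indanes and chiral-acid-catalysed substitutions of tertiary propargylic carbinols through contact ion pairs; new here are the intramolecular, bridged version on a dienone and its control by a chiral anion. C-10 is set by the E-enone geometry and a chair-like transition state in which the prenyl group (cis to the diene chain) becomes pseudo-axial and the bulky aryl group takes the pseudo-axial position anti to it, so that it is not gauche to both C-10 substituents, which leaves acetyl on the arene side. C-9 and C-5 follow because the aryl group can reach the allyl cation only on the face that carries it, and the absolute sense comes from the chiral counter-anion. The step needs arylation at the CH terminus and not at the methyl-bearing terminus of the allyl cation: the ortho-methoxy group should lie over the less hindered, more cationic methyl-bearing side and hold the free ortho carbon over the CH terminus, and alkylation at the tertiary terminus is reversible under the acid. It also needs ring closure to outrun loss of a proton, which is tolerated because protonation of the resulting styrene re-forms 15.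

**Step 8**
Reactants: 17 the silylalkyne
Product: 19 1,1'-[(5R,9R,10S)-1,4-dimethoxy-7-methyl-10-(3-methylbut-2-en-1-yl)-8,9-dihydro-5H-5,9-methanobenzo[7]annulene-9,10-diyl]bis(ethan-1-one), via terminal alkyne 18 (not isolated)
Conditions: K2CO3, MeOH, rt; then PdCl2(MeCN)2 (5 mol %), MeCN–H2O, rt
Reagents that add atoms: water, O
Why: Base-mediated C–Si cleavage, then palladium-dichloride-catalysed Markovnikov hydration of the terminal alkyne assisted by 5-exo attack of the neighbouring ketone oxygen, which should leave the prenyl and ring alkenes untouched; no stereocentre changes.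

**Step 9**
Reactants: 19 the bis(methyl ketone)
Product: 21 (4aS,5R,8aR)-7-methyl-4a-(3-methylbut-2-en-1-yl)-2,3,4a,5,8,8a-hexahydronaphthalene-1,4-dione bridged from C-5 to C-8a by a 3,6-dimethoxy-1,2-phenylene unit, via dilithium bis-enolate 20 (not isolated)
Conditions: LiN(SiMe3)2 (2.3 equiv), THF, −78 °C (ketone added to base); CuCl2 (2.3 equiv), DMF, −78 → 0 °C
Reagents that add atoms: none
Why: Intramolecular oxidative enolate coupling, in which both ketones can enolise only towards their methyl groups and one-electron oxidation by CuCl2 joins the two α-carbons to the six-membered 1,4-diketone; the stereocentres are not involved.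

**Step 10**
Reactants: 21 the saturated 1,4-diketone
Product: 22 (4aS,5R,8aR)-7-methyl-4a-(3-methylbut-2-en-1-yl)-4a,5,8,8a-tetrahydronaphthalene-1,4-dione bridged from C-5 to C-8a by a 3,6-dimethoxy-1,2-phenylene unit
Conditions: 2-iodoxybenzoic acid (IBX, 2.5 equiv), DMSO, 65 °C
Reagents that add atoms: none
Why: IBX dehydrogenation of a ketone to the enone, here at the only CH2–CH2 unit that carries α-hydrogens, with the quaternary carbons preventing aromatisation.

**Step 11**
Reactants: 22 the enedione bis(methyl ether)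
Product: 24 (4aS,5R,8aR)-7-methyl-4a-(3-methylbut-2-en-1-yl)-4a,5,8,8a-tetrahydronaphthalene-1,4-dione bridged from C-5 to C-8a by a 3,6-dihydroxy-1,2-phenylene unit (CNP0166383.1), via quinone 23 (not isolated)
Conditions: (NH4)2Ce(NO3)6 (2.5 equiv), MeCN–H2O, 0 °C; then aq Na2S2O4, EtOAc, rt
Reagents that add atoms: water, O
Why: Oxidative demethylation of a 1,4-dimethoxyarene to the para-quinone (water supplies the oxygens, methanol leaves), then dithionite reduction of the quinone, by far the stronger oxidant next to the non-aromatisable enedione, to the hydroquinone; the bridgehead stereocentres cannot epimerise.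

**Compound list**

1 | 2,5-dimethoxybenzoyl chloride | COc1ccc(OC)c(C(=O)Cl)c1 | starting material
2 | ethynyltrimethylsilane | C#C[Si](C)(C)C | starting material
3 | 1-(2,5-dimethoxyphenyl)-3-(trimethylsilyl)prop-2-yn-1-one | COc1ccc(OC)c(C(=O)C#C[Si](C)(C)C)c1 | intermediate
4 | methyl (2E)-4-bromo-3-methylbut-2-enoate | COC(=O)/C=C(\C)CBr | starting material
5 | bromozinc dienolate of 4, written C-bound | COC(=O)/C=C(\C)C[Zn]Br | intermediate
6 | 6-(2,5-dimethoxyphenyl)-4-methyl-6-[(trimethylsilyl)ethynyl]-5,6-dihydro-2H-pyran-2-one (racemic) | COc1ccc(OC)c(c1)C1(C#C[Si](C)(C)C)CC(C)=CC(=O)O1 | intermediate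
7 | 6-(2,5-dimethoxyphenyl)-4-methyl-6-[(trimethylsilyl)ethynyl]-5,6-dihydro-2H-pyran-2-ol (epimer mixture) | COc1ccc(OC)c(c1)C1(C#C[Si](C)(C)C)CC(C)=CC(O)O1 | intermediate
8 | 5-bromo-2-methylpent-2-ene | CC(C)=CCCBr | starting material
9 | triphenylphosphine | c1ccc(cc1)P(c1ccccc1)c1ccccc1 | starting material
10 | (4-methylpent-3-en-1-yl)triphenylphosphonium bromide | CC(C)=CCC[P+](c1ccccc1)(c1ccccc1)c1ccccc1.[Br-] | intermediate
11 | (4-methylpent-3-en-1-ylidene)triphenyl-λ5-phosphane | CC(C)=CCC=P(c1ccccc1)(c1ccccc1)c1ccccc1 | intermediate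
12 | 6-methyl-3-(triphenyl-λ5-phosphanylidene)hept-5-en-2-one | CC(=O)C(CC=C(C)C)=P(c1ccccc1)(c1ccccc1)c1ccccc1 | intermediate
13 | (2Z)-5-(2,5-dimethoxyphenyl)-5-hydroxy-3-methyl-7-(trimethylsilyl)hept-2-en-6-ynal (racemic) | COc1ccc(OC)c(c1)C(O)(C#C[Si](C)(C)C)C/C(C)=C\C=O | intermediate
14 | (3E,5Z)-8-(2,5-dimethoxyphenyl)-8-hydroxy-6-methyl-3-(3-methylbut-2-en-1-yl)-10-(trimethylsilyl)deca-3,5-dien-9-yn-2-one (racemic) | CC(=O)/C(CC=C(C)C)=C/C=C(C)\CC(O)(C#C[Si](C)(C)C)c1cc(OC)ccc1OC | intermediate
15 | C-8 carbocation of 14 (propargylic, benzylic) | CC(=O)/C(CC=C(C)C)=C/C=C(C)\C[C+](C#C[Si](C)(C)C)c1cc(OC)ccc1OC | intermediate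
16 | 6-acetyl-5-(2,5-dimethoxyphenyl)-3-methyl-6-(3-methylbut-2-en-1-yl)-5-[(trimethylsilyl)ethynyl]cyclohex-2-en-1-ylium (aryl trans to prenyl) | CC(C)=CC[C@@]2(C(C)=O)[C@](C#C[Si](C)(C)C)(c1cc(OC)ccc1OC)CC(C)=C[CH+]2 | intermediate
17 | 1-[(5R,9R,10S)-1,4-dimethoxy-7-methyl-10-(3-methylbut-2-en-1-yl)-9-[(trimethylsilyl)ethynyl]-8,9-dihydro-5H-5,9-methanobenzo[7]annulen-10-yl]ethan-1-one | CC(C)=CC[C@@]2(C(C)=O)[C@@]3(C#C[Si](C)(C)C)CC(C)=C[C@@H]2c1c(OC)ccc(OC)c13 | intermediate
18 | 17 without the silyl group (9-ethynyl compound, same configuration) | CC(C)=CC[C@@]2(C(C)=O)[C@@]3(C#C)CC(C)=C[C@@H]2c1c(OC)ccc(OC)c13 | intermediate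
19 | 1,1'-[(5R,9R,10S)-1,4-dimethoxy-7-methyl-10-(3-methylbut-2-en-1-yl)-8,9-dihydro-5H-5,9-methanobenzo[7]annulene-9,10-diyl]bis(ethan-1-one) | CC(C)=CC[C@@]2(C(C)=O)[C@@]3(C(C)=O)CC(C)=C[C@@H]2c1c(OC)ccc(OC)c13 | intermediate
20 | dilithium bis-enolate of 19 | [Li+].[Li+].CC(C)=CC[C@@]2(C([O-])=C)[C@@]3(C([O-])=C)CC(C)=C[C@@H]2c1c(OC)ccc(OC)c13 | intermediate
21 | (4aS,5R,8aR)-7-methyl-4a-(3-methylbut-2-en-1-yl)-2,3,4a,5,8,8a-hexahydronaphthalene-1,4-dione, C-5/C-8a bridged by 3,6-dimethoxy-1,2-phenylene | CC(C)=CC[C@@]12C(=O)CCC(=O)[C@@]13CC(C)=C[C@@H]2c1c(OC)ccc(OC)c13 | intermediate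
22 | (4aS,5R,8aR)-7-methyl-4a-(3-methylbut-2-en-1-yl)-4a,5,8,8a-tetrahydronaphthalene-1,4-dione, C-5/C-8a bridged by 3,6-dimethoxy-1,2-phenylene | CC(C)=CC[C@@]12C(=O)C=CC(=O)[C@@]13CC(C)=C[C@@H]2c1c(OC)ccc(OC)c13 | intermediate
23 | quinone of 22 (ring B as para-benzoquinone, configuration unchanged) | CC(C)=CC[C@@]12C(=O)C=CC(=O)[C@@]13CC(C)=C[C@@H]2C1=C3C(=O)C=CC1=O | intermediate
24 | (4aS,5R,8aR)-7-methyl-4a-(3-methylbut-2-en-1-yl)-4a,5,8,8a-tetrahydronaphthalene-1,4-dione, C-5/C-8a bridged by 3,6-dihydroxy-1,2-phenylene (CNP0166383.1) | CC(C)=CC[C@@]12C(=O)C=CC(=O)[C@@]13CC(C)=C[C@@H]2c1c(O)ccc(O)c13 | target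

**Step count**

Total: 11 steps. Longest linear sequence: 9 steps (steps 1–3 and 6–11).

**Steps most likely to fail**

1. Step 7. The cation may lose a proton to the conjugated triene without closing; the arene may alkylate the methyl-bearing allyl terminus; the closure may give the other relative configuration at C-10; or the chiral anion may discriminate the faces poorly. Fallback, from 14 to 17: dehydration with methyl N-(triethylammoniosulfonyl)carbamate (benzene, 50 °C) should give (3E,5Z,7Z)-8-(2,5-dimethoxyphenyl)-6-methyl-3-(3-methylbut-2-en-1-yl)-10-(trimethylsilyl)deca-3,5,7-trien-9-yn-2-one F1, with the slim alkyne cis to the chain. Heating (xylene, 140 °C) should close it by a thermal disrotatory 6π electrocyclisation, in which the two outside groups (aryl and acetyl) become cis, to racemic 1-{6-(2,5-dimethoxyphenyl)-4-methyl-1-(3-methylbut-2-en-1-yl)-6-[(trimethylsilyl)ethynyl]cyclohexa-2,4-dien-1-yl}ethan-1-one F2. CF3CO2H (CH2Cl2, 0 °C) should protonate the diene CH next to the aryl-bearing carbon, and the allyl cation should close by Friedel–Crafts alkylation to racemic 17, that is 17 together with 1-[(5S,9S,10R)-1,4-dimethoxy-7-methyl-10-(3-methylbut-2-en-1-yl)-9-[(trimethylsilyl)ethynyl]-8,9-dihydro-5H-5,9-methanobenzo[7]annulen-10-yl]ethan-1-one F3. The two are separated by preparative HPLC on a chiral stationary phase, and the route is rejoined at 17.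

2. Step 6. The α-branched acyl ylide may react too slowly with the small amount of open aldehyde, and the tertiary hydroxyl may add to the new enone. Fallback, from 7 to 14: the more reactive ester ylide methyl 5-methyl-2-(triphenyl-λ5-phosphanylidene)hex-4-enoate F4 (from methyl (triphenylphosphoranylidene)acetate and prenyl bromide, then NaOH) should give with 7 (toluene, 80 °C) methyl (2E,4Z)-7-(2,5-dimethoxyphenyl)-7-hydroxy-5-methyl-2-(3-methylbut-2-en-1-yl)-9-(trimethylsilyl)nona-2,4-dien-8-ynoate F5. MeNH(OMe)·HCl and i-PrMgCl (THF, −20 °C) should convert the ester into (2E,4Z)-7-(2,5-dimethoxyphenyl)-7-hydroxy-N-methoxy-N,5-dimethyl-2-(3-methylbut-2-en-1-yl)-9-(trimethylsilyl)nona-2,4-dien-8-ynamide F6, and MeMgBr (THF, 0 °C) should then give 14.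

3. Step 9. A mono-enolate may close by aldol addition onto the other ketone, or the enolates may couple between molecules or be chlorinated. Fallback, from 19 to 21: Me3SiOTf and Et3N (CH2Cl2, 0 °C) should give, without any free enolate, the bis(silyl enol ether) (5R,9S,10S)-1,4-dimethoxy-7-methyl-10-(3-methylbut-2-en-1-yl)-9,10-bis{1-[(trimethylsilyl)oxy]ethenyl}-8,9-dihydro-5H-5,9-methanobenzo[7]annulene F7. Ag2O in DMSO (65 °C) should then couple the two enol ether carbons oxidatively to 21.

**Further compounds**

F1 | step 7 | (3E,5Z,7Z)-8-(2,5-dimethoxyphenyl)-6-methyl-3-(3-methylbut-2-en-1-yl)-10-(trimethylsilyl)deca-3,5,7-trien-9-yn-2-one | CC(=O)/C(CC=C(C)C)=C/C=C(C)\C=C(/C#C[Si](C)(C)C)c1cc(OC)ccc1OC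
F2 | step 7 | racemic 1-{6-(2,5-dimethoxyphenyl)-4-methyl-1-(3-methylbut-2-en-1-yl)-6-[(trimethylsilyl)ethynyl]cyclohexa-2,4-dien-1-yl}ethan-1-one, aryl cis to acetyl (enantiomer leading to 17 drawn) | CC(C)=CC[C@@]2(C(C)=O)[C@](C#C[Si](C)(C)C)(c1cc(OC)ccc1OC)C=C(C)C=C2
F3 | step 7 | 1-[(5S,9S,10R)-1,4-dimethoxy-7-methyl-10-(3-methylbut-2-en-1-yl)-9-[(trimethylsilyl)ethynyl]-8,9-dihydro-5H-5,9-methanobenzo[7]annulen-10-yl]ethan-1-one (enantiomer of 17) | CC(C)=CC[C@]2(C(C)=O)[C@]3(C#C[Si](C)(C)C)CC(C)=C[C@H]2c1c(OC)ccc(OC)c13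
F4 | step 6 | methyl 5-methyl-2-(triphenyl-λ5-phosphanylidene)hex-4-enoate | COC(=O)C(CC=C(C)C)=P(c1ccccc1)(c1ccccc1)c1ccccc1
F5 | step 6 | methyl (2E,4Z)-7-(2,5-dimethoxyphenyl)-7-hydroxy-5-methyl-2-(3-methylbut-2-en-1-yl)-9-(trimethylsilyl)nona-2,4-dien-8-ynoate | COC(=O)/C(CC=C(C)C)=C/C=C(C)\CC(O)(C#C[Si](C)(C)C)c1cc(OC)ccc1OC
F6 | step 6 | (2E,4Z)-7-(2,5-dimethoxyphenyl)-7-hydroxy-N-methoxy-N,5-dimethyl-2-(3-methylbut-2-en-1-yl)-9-(trimethylsilyl)nona-2,4-dien-8-ynamide | CON(C)C(=O)/C(CC=C(C)C)=C/C=C(C)\CC(O)(C#C[Si](C)(C)C)c1cc(OC)ccc1OC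
F7 | step 9 | (5R,9S,10S)-1,4-dimethoxy-7-methyl-10-(3-methylbut-2-en-1-yl)-9,10-bis{1-[(trimethylsilyl)oxy]ethenyl}-8,9-dihydro-5H-5,9-methanobenzo[7]annulene | CC(C)=CC[C@@]2(C(=C)O[Si](C)(C)C)[C@@]3(C(=C)O[Si](C)(C)C)CC(C)=C[C@@H]2c1c(OC)ccc(OC)c13
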